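**Retrosynthetic overview**
1. Target ⇒ allyl ester (Pd deallylation). Its (Z)-enoic acid C=C ⇒ aldehyde + diaryl phosphonate (Z-selective Horner–Wadsworth–Emmons). The aldehyde and the (E)-trisubstituted alkene ⇒ Claisen rearrangement of the vinyl ether of a 2-methylallyl carbinol.
2. Key disconnection: the bond between the terminal CH2 of the CH2CH2 spacer on the stereocentre and the α-carbon of the methyl (Z)-enoate ⇒ primary alkyl radical from a redox-active ester + (E)-α-bromo enoate, joined by nickel-electrocatalytic decarboxylative alkenylation.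
3. Enabling feature: that α-carbon is the sp2 α-carbon of an acrylate unit (C=C conjugated to CO2Me), so it can carry bromine with fixed geometry and add readily to low-valent nickel; its partner is an unbranched primary CH2 two carbons from the only stereocentre. The trisubstituted alkene of the long chain is kept latent as the 2-methylallyl carbinol, so the radical has no alkene in a 5-hexenyl position.
4. Stereocentre from (S)-limonene: ring C=C opened by ozonolysis (ketone/acetal), methyl ketone degraded to the acid (haloform), aldehyde extended with isopropenyl Grignard.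
5. Rings: none is formed. The only ring, the furan-2(5H)-one, enters intact as 4-bromofuran-2(5H)-one (B-alkyl Suzuki coupling, then Still–Gennari-type bromo-olefination).

Key step: step 9

Remark: the carbinol centre formed in the Grignard step is an inconsequential epimer mixture that the Claisen rearrangement erases; it is left undefined in names and SMILES, and the two C-substituted phosphonates are racemic at the phosphorus-bearing carbon.

Step 1
Reactants: 1 (S)-(−)-limonene
Product: 2 (5S)-7,7-dimethoxy-5-(prop-1-en-2-yl)heptan-2-one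
Conditions: O3 (1 equiv), CH2Cl2/MeOH 5:1, −78 °C; TsOH·H2O (cat.), −78 °C → rt; NaHCO3; Me2S, rt
Reagents that add atoms: ozone [O-][O+]=O; methanol CO
Why: Chemoselective ozonolysis: ozone attacks the electron-rich trisubstituted ring alkene much faster than the 1,1-disubstituted isopropenyl group, and Criegee cleavage in methanol with acid-catalysed acetalisation of the aldehyde terminus and reductive work-up is the established way to open a 1-methylcyclohexene to a methyl ketone and a dimethyl acetal, the stereocentre staying untouched.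

Step 2
Reactants: 2 (5S)-7,7-dimethoxy-5-(prop-1-en-2-yl)heptan-2-one
Product: 4 (4S)-6-oxo-4-(prop-1-en-2-yl)hexanoic acid, via acetal acid 3 (not isolated)
Conditions: aq. NaOCl (3.3 equiv), NaOH, 1,4-dioxane/H2O, 0 °C → rt; Na2SO3; then 2 M HCl (pH 1), THF, rt
Reagents that add atoms: sodium hydroxide [Na+].[OH-]; water O
Why: Haloform (Lieben) degradation of the methyl ketone in strongly basic hypochlorite, where the isolated isopropenyl alkene is not attacked, shortens the chain by one carbon to the carboxylate, and acidification after destruction of the oxidant hydrolyses the dimethyl acetal to the aldehyde.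

Step 3
Reactants: 4 (4S)-6-oxo-4-(prop-1-en-2-yl)hexanoic acid
Product: 5 (4S)-6-hydroxy-7-methyl-4-(prop-1-en-2-yl)oct-7-enoic acid (C6 epimer mixture)
Conditions: isopropenylmagnesium bromide (2.5 equiv), THF, −78 → 0 °C; aq. NH4Cl
Reagents that add atoms: isopropenylmagnesium bromide CC(=C)[Mg]Br
Why: Grignard 1,2-addition: the first equivalent turns the acid into an unreactive magnesium carboxylate and the next adds to the aldehyde, the new carbinol centre being formed without control because both epimers converge in step 12.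

Step 4
Reactants: 5 (4S)-6-hydroxy-7-methyl-4-(prop-1-en-2-yl)oct-7-enoic acid
Product: 6 1,3-dioxoisoindolin-2-yl (4S)-6-hydroxy-7-methyl-4-(prop-1-en-2-yl)oct-7-enoate (C6 epimer mixture)
Conditions: N-hydroxyphthalimide (1.1 equiv), N,N'-diisopropylcarbodiimide (1.1 equiv), CH2Cl2, 0 °C → rt
Reagents that add atoms: N-hydroxyphthalimide O=C1c2ccccc2C(=O)N1O
Why: Carbodiimide (Steglich-type) esterification without an acyl-transfer catalyst: the acidic N-hydroxyphthalimide captures the O-acylisourea far faster than the hindered secondary alcohol does, giving the redox-active ester.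

Step 5
Reactants: 7 methyl 2-[bis(2,2,2-trifluoroethoxy)phosphoryl]acetate
Product: 9 methyl 2-bromo-2-[bis(2,2,2-trifluoroethoxy)phosphoryl]acetate, via dibromophosphonate 8 (not isolated)
Conditions: aq. NaOBr (2.2 equiv), 0 °C; then SnCl2·2H2O (1 equiv), EtOH/H2O, 0 °C
Reagents that add atoms: sodium hypobromite [Na+].[O-]Br
Why: Exhaustive α-bromination of the acidic phosphonoacetate methylene with hypobromite followed by reductive removal of one bromine with SnCl2 is the known route to mono-α-bromophosphonoacetates and avoids the mixtures of direct monobromination.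

Step 6
Reactants: 10 3,3-diethoxyprop-1-ene; 11 4-bromofuran-2(5H)-one
Product: 13 4-(3,3-diethoxypropyl)furan-2(5H)-one, via alkylborane 12 (not isolated)
Conditions: 10, 9-BBN (1.1 equiv), THF, 0 °C → rt; then 11, PdCl2(dppf) (5 mol%), AsPh3 (10 mol%), K3PO4 (aq.), DMF, rt
Reagents that add atoms: none
Why: Anti-Markovnikov hydroboration of the monosubstituted alkene and B-alkyl Suzuki–Miyaura coupling of the alkylborane with the β-bromobutenolide, a vinylogous acyl bromide that undergoes fast oxidative addition, attach the side chain to the intact lactone ring.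

Step 7
Reactants: 13 4-(3,3-diethoxypropyl)furan-2(5H)-one
Product: 14 3-(5-oxo-2,5-dihydrofuran-3-yl)propanal
Conditions: 1 M HCl, THF, rt
Reagents that add atoms: water O
Why: Acid-catalysed acetal hydrolysis, to which the β-alkyl butenolide is inert.

Step 8
Reactants: 14 3-(5-oxo-2,5-dihydrofuran-3-yl)propanal; 9 methyl 2-bromo-2-[bis(2,2,2-trifluoroethoxy)phosphoryl]acetate
Product: 15 methyl (2E)-2-bromo-5-(5-oxo-2,5-dihydrofuran-3-yl)pent-2-enoate
Conditions: 9 (1.2 equiv), KOtBu (1.15 equiv), 18-crown-6, THF, −78 °C; then 14, −78 °C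
Reagents that add atoms: none
Why: Still–Gennari-type Horner–Wadsworth–Emmons olefination: the bis(trifluoroethyl) α-bromophosphonate reacts under kinetic control to place the ester cis to the aldehyde-derived chain, which for the α-bromo enoate is the E isomer, and the stabilised potassium phosphonate does not enolise the butenolide at −78 °C.

Step 9
Reactants: 6 1,3-dioxoisoindolin-2-yl (4S)-6-hydroxy-7-methyl-4-(prop-1-en-2-yl)oct-7-enoate; 15 methyl (2E)-2-bromo-5-(5-oxo-2,5-dihydrofuran-3-yl)pent-2-enoate
Product: 16 methyl (2Z,5S)-7-hydroxy-8-methyl-2-[3-(5-oxo-2,5-dihydrofuran-3-yl)propylidene]-5-(prop-1-en-2-yl)non-8-enoate (C7 epimer mixture)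
Conditions: 6 (1.5 equiv), 15 (1 equiv), NiCl2·6H2O (20 mol%), 2,2'-bipyridine (20 mol%), AgNO3 (0.3 equiv), DMF, Mg anode / reticulated vitreous carbon cathode, constant current, undivided cell, rt
Reagents that add atoms: none
Why: Cathodic reduction of the bipyridine nickel dichloride, on a cathode coated in situ with silver nanoparticles from AgNO3, gives low-valent nickel that adds oxidatively to the C–Br bond of 15 with retention, while single-electron reduction of 6 expels CO2 and phthalimide anion to give the primary alkyl radical, which the alkenylnickel species captures before reductive elimination from trivalent nickel forms the CH2–C(sp2) bond. The closest known reaction type is the nickel-electrocatalytic decarboxylative alkenylation of redox-active esters with alkenyl halides used for the modular assembly of polyene terpenoids. No ring is closed. No stereocentre is formed: the existing one lies two carbons from the radical centre and is not involved, and the alkene geometry is inherited from 15 (ester cis to the chain, the Z-enoate of the target). The step needs radical capture by nickel to outrun intramolecular radical reactions, which the substrate secures because the trisubstituted alkene that would sit in a 5-hexenyl relationship is still absent and the two alkenes present are in 4-pentenyl and 6-heptenyl relationships, whose cyclisations are orders of magnitude slower. It also needs chemoselective reduction, which the mild potential of the nickel couple secures, since the methyl ester, the butenolide and the free hydroxyl are inert there.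

Step 10
Reactants: 17 diphenyl phosphite; 18 prop-2-en-1-yl 2-bromoacetate
Product: 19 prop-2-en-1-yl 2-(diphenoxyphosphoryl)acetate
Conditions: Et3N (1.1 equiv), CH2Cl2, 0 °C → rt
Reagents that add atoms: none
Why: Michaelis–Becker-type P-alkylation of diphenyl phosphite with the activated α-bromo ester gives the diaryl phosphonoacetate needed for Z-selective olefination.

Step 11
Reactants: 19 prop-2-en-1-yl 2-(diphenoxyphosphoryl)acetate; 20 5-bromo-2-methylpent-2-ene
Product: 21 prop-2-en-1-yl 2-(diphenoxyphosphoryl)-6-methylhept-5-enoate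
Conditions: NaH (0.95 equiv), DMF, 0 °C; then 20, NaI (cat.), 50 °C
Reagents that add atoms: none
Why: SN2 C-alkylation of the stabilised phosphonoacetate anion by the primary homoallylic bromide under iodide catalysis installs the 4-methylpent-3-enyl branch, a slight deficit of base limiting dialkylation.

Step 12
Reactants: 16 methyl (2Z,5S)-7-hydroxy-8-methyl-2-[3-(5-oxo-2,5-dihydrofuran-3-yl)propylidene]-5-(prop-1-en-2-yl)non-8-enoate
Product: 23 methyl (2Z,5S,7E)-8-methyl-11-oxo-2-[3-(5-oxo-2,5-dihydrofuran-3-yl)propylidene]-5-(prop-1-en-2-yl)undec-7-enoate, via allyl vinyl ether 22 (not isolated)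
Conditions: ethyl vinyl ether (solvent), Hg(OAc)2 (0.2 equiv), reflux; evaporate; toluene, 120 °C, sealed tube
Reagents that add atoms: ethyl vinyl ether C=COCC
Why: Mercury-catalysed transfer vinylation and Claisen rearrangement: the [3,3]-sigmatropic shift through a chair transition state with the carbinol substituent equatorial forms the new C–C bond at the methylene terminus and the trisubstituted alkene with E geometry, and erases the epimeric carbinol centre.

Step 13
Reactants: 23 methyl (2Z,5S,7E)-8-methyl-11-oxo-2-[3-(5-oxo-2,5-dihydrofuran-3-yl)propylidene]-5-(prop-1-en-2-yl)undec-7-enoate; 21 prop-2-en-1-yl 2-(diphenoxyphosphoryl)-6-methylhept-5-enoate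
Product: 24 prop-2-en-1-yl (2Z,6E,9S,12Z)-12-(methoxycarbonyl)-6-methyl-2-(4-methylpent-3-en-1-yl)-15-(5-oxo-2,5-dihydrofuran-3-yl)-9-(prop-1-en-2-yl)pentadeca-2,6,12-trienoate
Conditions: 21 (1.3 equiv), NaH (1.2 equiv), THF, 0 °C; then 23, −78 → 0 °C
Reagents that add atoms: none
Why: Z-selective Horner–Wadsworth–Emmons olefination with a diaryl phosphonate (fast, irreversible collapse of the cis-oxaphosphetane) places the allyl ester cis to the chain, and the preformed sodium phosphonate adds to the aldehyde faster than to the methyl enoate or the butenolide.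

Step 14
Reactants: 24 prop-2-en-1-yl (2Z,6E,9S,12Z)-12-(methoxycarbonyl)-6-methyl-2-(4-methylpent-3-en-1-yl)-15-(5-oxo-2,5-dihydrofuran-3-yl)-9-(prop-1-en-2-yl)pentadeca-2,6,12-trienoate
Product: 25 (2Z,6E,9S,12Z)-12-(methoxycarbonyl)-6-methyl-2-(4-methylpent-3-en-1-yl)-15-(5-oxo-2,5-dihydrofuran-3-yl)-9-(prop-1-en-2-yl)pentadeca-2,6,12-trienoic acid
Conditions: Pd(PPh3)4 (5 mol%), morpholine (5 equiv), THF, rt
Reagents that add atoms: none
Why: Tsuji–Trost deallylation: zerovalent palladium ionises only the allyl ester to a π-allyl complex that morpholine traps, releasing the acid under neutral conditions that leave the methyl ester, the butenolide and all alkene geometries untouched.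

**Compound list**
1 | (S)-(−)-limonene, (4S)-1-methyl-4-(prop-1-en-2-yl)cyclohex-1-ene | CC1=CC[C@H](CC1)C(C)=C | starting material
2 | (5S)-7,7-dimethoxy-5-(prop-1-en-2-yl)heptan-2-one | C=C(C)[C@H](CC(OC)OC)CCC(C)=O | intermediate
3 | (4S)-6,6-dimethoxy-4-(prop-1-en-2-yl)hexanoic acid | C=C(C)[C@H](CC(OC)OC)CCC(=O)O | intermediate
4 | (4S)-6-oxo-4-(prop-1-en-2-yl)hexanoic acid | C=C(C)[C@H](CC=O)CCC(=O)O | intermediate
5 | (4S)-6-hydroxy-7-methyl-4-(prop-1-en-2-yl)oct-7-enoic acid (C6 epimer mixture) | C=C(C)[C@H](CC(O)C(C)=C)CCC(=O)O | intermediate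
6 | 1,3-dioxoisoindolin-2-yl (4S)-6-hydroxy-7-methyl-4-(prop-1-en-2-yl)oct-7-enoate (C6 epimer mixture) | C=C(C)[C@H](CC(O)C(C)=C)CCC(=O)ON1C(=O)c2ccccc2C1=O | intermediate
7 | methyl 2-[bis(2,2,2-trifluoroethoxy)phosphoryl]acetate | COC(=O)CP(=O)(OCC(F)(F)F)OCC(F)(F)F | starting material
8 | methyl 2,2-dibromo-2-[bis(2,2,2-trifluoroethoxy)phosphoryl]acetate | COC(=O)C(Br)(Br)P(=O)(OCC(F)(F)F)OCC(F)(F)F | intermediate
9 | methyl 2-bromo-2-[bis(2,2,2-trifluoroethoxy)phosphoryl]acetate (racemic) | COC(=O)C(Br)P(=O)(OCC(F)(F)F)OCC(F)(F)F | intermediate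
10 | 3,3-diethoxyprop-1-ene (acrolein diethyl acetal) | C=CC(OCC)OCC | starting material
11 | 4-bromofuran-2(5H)-one | BrC1=CC(=O)OC1 | starting material
12 | 9-(3,3-diethoxypropyl)-9-borabicyclo[3.3.1]nonane | CCOC(CCB1C2CCCC1CCC2)OCC | intermediate
13 | 4-(3,3-diethoxypropyl)furan-2(5H)-one | CCOC(CCC1=CC(=O)OC1)OCC | intermediate
14 | 3-(5-oxo-2,5-dihydrofuran-3-yl)propanal | O=CCCC1=CC(=O)OC1 | intermediate
15 | methyl (2E)-2-bromo-5-(5-oxo-2,5-dihydrofuran-3-yl)pent-2-enoate | COC(=O)/C(Br)=C\CCC1=CC(=O)OC1 | intermediate
16 | methyl (2Z,5S)-7-hydroxy-8-methyl-2-[3-(5-oxo-2,5-dihydrofuran-3-yl)propylidene]-5-(prop-1-en-2-yl)non-8-enoate (C7 epimer mixture) | C=C(C)[C@H](CC(O)C(C)=C)CC/C(=C/CCC1=CC(=O)OC1)C(=O)OC | intermediate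
17 | diphenyl phosphite | O=[PH](Oc1ccccc1)Oc1ccccc1 | starting material
18 | prop-2-en-1-yl 2-bromoacetate (allyl bromoacetate) | C=CCOC(=O)CBr | starting material
19 | prop-2-en-1-yl 2-(diphenoxyphosphoryl)acetate | C=CCOC(=O)CP(=O)(Oc1ccccc1)Oc1ccccc1 | intermediate
20 | 5-bromo-2-methylpent-2-ene | CC(C)=CCCBr | starting material
21 | prop-2-en-1-yl 2-(diphenoxyphosphoryl)-6-methylhept-5-enoate (racemic) | C=CCOC(=O)C(CCC=C(C)C)P(=O)(Oc1ccccc1)Oc1ccccc1 | intermediate
22 | methyl (2Z,5S)-7-(ethenyloxy)-8-methyl-2-[3-(5-oxo-2,5-dihydrofuran-3-yl)propylidene]-5-(prop-1-en-2-yl)non-8-enoate (C7 epimer mixture) | C=C(C)[C@H](CC(OC=C)C(C)=C)CC/C(=C/CCC1=CC(=O)OC1)C(=O)OC | intermediate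
23 | methyl (2Z,5S,7E)-8-methyl-11-oxo-2-[3-(5-oxo-2,5-dihydrofuran-3-yl)propylidene]-5-(prop-1-en-2-yl)undec-7-enoate | C=C(C)[C@H](C/C=C(\C)CCC=O)CC/C(=C/CCC1=CC(=O)OC1)C(=O)OC | intermediate
24 | prop-2-en-1-yl (2Z,6E,9S,12Z)-12-(methoxycarbonyl)-6-methyl-2-(4-methylpent-3-en-1-yl)-15-(5-oxo-2,5-dihydrofuran-3-yl)-9-(prop-1-en-2-yl)pentadeca-2,6,12-trienoate | C=C(C)[C@H](C/C=C(\C)CC/C=C(/CCC=C(C)C)C(=O)OCC=C)CC/C(=C/CCC1=CC(=O)OC1)C(=O)OC | intermediate
25 | (2Z,6E,9S,12Z)-12-(methoxycarbonyl)-6-methyl-2-(4-methylpent-3-en-1-yl)-15-(5-oxo-2,5-dihydrofuran-3-yl)-9-(prop-1-en-2-yl)pentadeca-2,6,12-trienoic acid (CNP0162600.1) | C=C(C)[C@H](C/C=C(\C)CC/C=C(/CCC=C(C)C)C(=O)O)CC/C(=C/CCC1=CC(=O)OC1)C(=O)OC | target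

**Step count and risks**
Total step count: 14. Longest linear sequence: 8 steps (1, 2, 3, 4, 9, 12, 13, 14).

Step 9. What may go wrong: loss of the alkene geometry at the alkenylnickel stage (through an oxygen-bound nickel allenoate), reductive debromination of 15 before the radical is captured, or intramolecular hydrogen abstraction from the carbinol C–H by the primary radical. Fallback without any radical capture at nickel: starting from 6, visible-light decarboxylative iodination (LiI, PPh3 cat., acetone, blue light) should give (5R)-7-iodo-2-methyl-5-(prop-1-en-2-yl)hept-1-en-3-ol F1. Alkylation of the sodium salt of 7 with F1 (NaH, DMSO, rt → 40 °C) should give methyl (5S)-2-[bis(2,2,2-trifluoroethoxy)phosphoryl]-7-hydroxy-8-methyl-5-(prop-1-en-2-yl)non-8-enoate F2. Still–Gennari olefination of F2 with aldehyde 14 (KN(SiMe3)2, 18-crown-6, THF, −78 °C) then forms the Z-enoate directly and comes back to the route at 16. In this variant the CH2–Cα bond is made by enolate alkylation and the alkene by olefination.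

Step 12. What may go wrong: incomplete transfer vinylation of the hindered secondary alcohol, mercuration of the 1,1-disubstituted alkenes, and partial loss of E-selectivity in the rearrangement of an unsubstituted vinyl ether. Fallback: starting from 16, Eschenmoser–Claisen rearrangement (CH3C(OMe)2NMe2, toluene, 110 °C), in which the amino substituent on the ketene acetal enforces the chair with the carbinol substituent equatorial, should give methyl (2Z,5S,7E)-11-(dimethylamino)-8-methyl-11-oxo-2-[3-(5-oxo-2,5-dihydrofuran-3-yl)propylidene]-5-(prop-1-en-2-yl)undec-7-enoate F3. Chemoselective reduction of the tertiary amide with Cp2Zr(H)Cl (THF, rt) should then give the aldehyde and comes back to the route at 23.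

Step 1. What may go wrong: over-oxidation, with ozone also cleaving the isopropenyl alkene, and incomplete acetalisation of the aldehyde terminus. Fallback: starting from 1, epoxidation with mCPBA (CH2Cl2, 0 °C), which is selective for the trisubstituted alkene, should give (4S)-1-methyl-4-(prop-1-en-2-yl)-7-oxabicyclo[4.1.0]heptane F4 as a cis/trans mixture. Periodic acid cleavage (H5IO6, THF/H2O) should give (3S)-6-oxo-3-(prop-1-en-2-yl)heptanal F5, and aldehyde-selective acetalisation (HC(OMe)3, MeOH, CeCl3·7H2O cat.) comes back to the route at 2.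

**Further compounds**
F1 | step 9 | (5R)-7-iodo-2-methyl-5-(prop-1-en-2-yl)hept-1-en-3-ol (C3 epimer mixture) | C=C(C)[C@H](CC(O)C(C)=C)CCI
F2 | step 9 | methyl (5S)-2-[bis(2,2,2-trifluoroethoxy)phosphoryl]-7-hydroxy-8-methyl-5-(prop-1-en-2-yl)non-8-enoate (mixture at C2 and C7) | C=C(C)[C@H](CC(O)C(C)=C)CCC(C(=O)OC)P(=O)(OCC(F)(F)F)OCC(F)(F)F
F3 | step 12 | methyl (2Z,5S,7E)-11-(dimethylamino)-8-methyl-11-oxo-2-[3-(5-oxo-2,5-dihydrofuran-3-yl)propylidene]-5-(prop-1-en-2-yl)undec-7-enoate | C=C(C)[C@H](C/C=C(\C)CCC(=O)N(C)C)CC/C(=C/CCC1=CC(=O)OC1)C(=O)OC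
F4 | step 1 | (4S)-1-methyl-4-(prop-1-en-2-yl)-7-oxabicyclo[4.1.0]heptane (cis/trans mixture) | CC1(O2)C2C[C@H](CC1)C(C)=C
F5 | step 1 | (3S)-6-oxo-3-(prop-1-en-2-yl)heptanal | C=C(C)[C@H](CC=O)CCC(C)=O
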